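## The problem

The target 29 is a dimeric flavonol. Two 3-hydroxy-2-arylchromen-4-one units are joined by a diaryl ether that runs from C4' of ring B of unit 1 (the 5-hydroxy-7-methoxy half) to C4' of ring B of unit 2 (the 5,7-dihydroxy half). It has no stereocentre, so the task is one of regiochemistry and of telling eight oxygens apart. Two of them are methyl ethers that must stay (O7 of unit 1, O3' of unit 2) and six are free (O3, O5 and O3' of unit 1; O3, O5 and O7 of unit 2). The two A rings are therefore differently substituted phloroglucinol rings that cannot be introduced in one operation, and every protecting group must leave under conditions that spare aryl methyl ethers. The diaryl ether carries an ortho oxygen on both B rings and has to be made between two electron-rich arenes. The finished 3-hydroxypyranones chelate metals and are oxidised by air in base, and free phloroglucinol rings are nucleophilic at C6 and C8. The C3 oxygens should therefore come late, and the phenols should travel as benzyl ethers that fall to neutral hydrogenolysis. The feature that opens the key step lies in ring A of unit 1: C4a sits between the two oxygen-bearing carbons C5 and C8a, and the methoxylated C7 is para to it. A cut at C4a–C4 thus leads to a 2-iodoresorcinol with a mirror plane through C4a and C7, whose two hydroxyls are interchangeable. Ring C then needs only C4 from carbon monoxide and C3–C2 from a terminal aryl alkyne, which is every atom of the ring except the 3-oxygen.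

## Retrosynthesis

**29 from 28.** The four benzyl–oxygen bonds at O5 and O3' of unit 1 and at O5 and O7 of unit 2 are cut last. Benzyl is preferred to methyl or silyl because the two methyl ethers of 29 must survive and a single neutral hydrogenolysis frees all four phenols. Compound 28 is the same skeleton with every phenol masked. The forward step must not reduce the pyranone C2=C3 bonds.

**28 from 26.** Both C3–O bonds are cut, which leads to the bis-flavone 26. The alternative of carrying the 3-oxygen through ring construction would rule out the alkyne-based ring closure. The two C2=C3 bonds of 26 are the only enol-ether alkenes in the molecule, so one dioxirane epoxidation followed by acid opening should hydroxylate both. The forward reaction needs all phenols capped, which 26 provides.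

**26 from 18, 23 and 13.** Ring C of unit 2 is cut at C4a–C4, C4–C3 and O1–C2. This gives the terminal alkyne 18 (unit 1 complete), carbon monoxide 13 and 3,5-bis(benzyloxy)-2-iodophenol 23. This cut is preferred to a diketone route because it repeats the reaction that builds unit 1, and because 23 brings O5 and O7 already benzylated, so 26 arrives fully protected. The forward reaction has to tolerate a flavone in the alkyne partner.

**18 from 17 and 16.** The ethynyl group of 18 is unmasked from the silyl alkyne 17, and 17 comes from 16 by benzylation of O5. The benzyl group on O5 is needed because a free, chelated 5-hydroxyl interferes with the later epoxidation. The triisopropylsilyl group is what keeps the two alkyne termini distinct up to this point.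

**16 from 12, 13 and 7 (key cut).** Ring C of unit 1 is cut at C4a–C4, C4–C3 and O1–C2. The fragments are 2-iodo-5-methoxybenzene-1,3-diol 12, carbon monoxide 13 and the mono-protected diyne 7. Against a chalcone or diketone route this cut needs no differentiation of the two ortho oxygens of ring A, because they are equivalent in 12. The 5-hydroxy-7-methoxy pattern therefore comes without a protecting group. The precursors are far simpler: a substituted benzene and a diaryl ether with two alkynes. The forward reaction must insert CO before the alkyne couples and must close ring C in the 6-endo mode.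

**7 from 6, 4, 5, 2, 3 and 1.** The terminal alkyne of 7 is traced to the aldehyde 6 by a one-carbon homologation. The silyl alkyne of 6 comes from the aryl iodide 4 and (triisopropylsilyl)acetylene 5. The diaryl ether C–O bond of 4 is cut to the fluoroaldehyde 2 and 4-iodo-2-methoxyphenol 3. The formyl group para to fluorine activates the substitution and later becomes the alkyne, while the iodide of 3 is inert in that step and becomes the second alkyne. Compound 2 is the benzyl ether of 4-fluoro-3-hydroxybenzaldehyde 1. The two handles (formyl and iodide) are thus distinct from the start.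

**12 from 11, 9 and 8; 23 from 22, 20 and 19.** The C–I bond of 12 is traced through the bis(methoxymethyl) ether 11 to the arene 9, made from 5-methoxyresorcinol 8. Directed lithiation between the two acetal oxygens is chosen over direct iodination of 8 because it fixes the site of iodine. In the same way 23 comes from the methoxymethyl ether 22, this from 20, and 20 from 3,5-bis(benzyloxy)phenol 19. Here the single acetal directs lithiation to its ortho position.

## Roads not taken

**Alternative 1:** The cut is through ring B of unit 1 at C3'–C4' and C5'–C6'. In the forward direction methyl 3-(benzyloxy)-2-oxo-2H-pyran-5-carboxylate A2 and the aryl ethynyl ether A3 would undergo an inverse-demand [4+2] cycloaddition and decarboxylative aromatisation to the benzoate A1.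
- Merits: the diaryl ether oxygen is in place before the ring exists, so no substitution at a donor-substituted aryl carbon is needed. Regiochemistry follows from the polarisation of both partners. The ester and the acetal are two well-differentiated handles.
- Weak points: A3 is an ynol ether that needs several steps and is thermally fragile, and A2 is not a stock compound. A1 contains neither pyranone ring, so a full flavone strategy is still required for both units.
- Comparison: this road is indifferent to the deactivating ortho-benzyloxy group that slows step 2, and its ester oxidation level suits diketone closures. The chosen plan sets against this a diaryl ether made in one substitution step from two purchasable arenes (4 from 2 and 3), and an aldehyde that becomes the alkyne in one step.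

**Alternative 2:** The cut is at O1–C8a in both units. In the forward direction a carbonate base in a dipolar aprotic solvent would make each enolate oxygen of the bis-diketone A5 displace an ortho fluoride, closing both C rings at once to give A4.
- Merits: both pyranones close in one metal-free operation, with no CO and no electron-rich aryl iodide. The 2,6-difluoroaryl ketones are symmetric, so there is no regiochemical question.
- Weak points: A4 has three C–F bonds where 29 has C–OH (C5 of unit 1, C5 and C7 of unit 2). Each must later be exchanged by an alkoxide on a chromenone that is itself open to attack at C2, and the 7-methoxy group of unit 1 is a competing leaving group. The unsymmetrical A5 needs two different Claisen condensations that must be kept apart. The 3-oxygens are still missing.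
- Comparison: this road closes both C rings in one step, where the chosen route needs two (steps 8 and 14), and it needs no pressure equipment. The chosen plan sets against this that every ring A oxygen is present at the right oxidation level from the first step, so no late carbon–fluorine exchange is required.

**Alternative 3:** The cut is at C3–C4 and O1–C2 of unit 2. In the forward direction the lithium enolate of the benzyloxyacetyl ketone A7 would open the benzodioxinone A8 at its carbonyl, and acid in the same flask would condense the freed phenol onto the ketone to give A6.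
- Merits: the 3-oxygen of unit 2 arrives with the ketone, so that unit needs no oxidation. Enolate acylation is robust and metal-free, and A6 is fully protected.
- Weak points: A8 and A7 each take several steps. The bromide of A6 must still be turned into unit 1, and the analogous acylating agent for unit 1 would have two different ortho oxygens (5-benzyloxy, 7-methoxy side) that must be told apart. Enolates of α-alkoxy ketones can also acylate on oxygen.
- Comparison: this road avoids the double oxidation of step 15 and the carbonylation of hindered iodides, and is the stronger plan in that respect. The chosen plan sets against this the symmetric iodide 12, which gives the 5-hydroxy-7-methoxy pattern with no differentiation step, and one reaction type that serves both units.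

Key step: step 8

## Route

Remark on the chemistry: the enaminones 15 and 25 have no fixed alkene geometry, and the bis-epoxide 27 forms as a mixture of stereoisomers whose four centres are destroyed in the same flask. Their SMILES are therefore written without configuration. Compound 29 has no stereocentre.

Step 1
Reactants: 1 4-fluoro-3-hydroxybenzaldehyde
Product: 2 3-(benzyloxy)-4-fluorobenzaldehyde
Conditions: BnBr, K2CO3, DMF, rt
Reagents that add atoms: benzyl bromide, BrCc1ccccc1
Why: Williamson etherification of the phenol; the formyl group and the aryl fluoride are inert to K2CO3 at room temperature.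

Step 2
Reactants: 2 3-(benzyloxy)-4-fluorobenzaldehyde; 3 4-iodo-2-methoxyphenol
Product: 4 3-(benzyloxy)-4-(4-iodo-2-methoxyphenoxy)benzaldehyde
Conditions: K2CO3, DMF, 120 °C
Reagents that add atoms: none
Why: Nucleophilic aromatic substitution; the fluoride is para to the formyl group, which stabilises the Meisenheimer intermediate, and the aryl iodide of 3 is untouched because no transition metal is present.

Step 3
Reactants: 4 3-(benzyloxy)-4-(4-iodo-2-methoxyphenoxy)benzaldehyde; 5 (triisopropylsilyl)acetylene
Product: 6 3-(benzyloxy)-4-{2-methoxy-4-[(triisopropylsilyl)ethynyl]phenoxy}benzaldehyde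
Conditions: PdCl2(PPh3)2 (2 mol %), CuI (4 mol %), Et3N, THF, rt
Reagents that add atoms: none
Why: Sonogashira coupling of an aryl iodide at room temperature; the aldehyde is tolerated and the bulky silyl group caps the alkyne for later use.

Step 4
Reactants: 6 3-(benzyloxy)-4-{2-methoxy-4-[(triisopropylsilyl)ethynyl]phenoxy}benzaldehyde
Product: 7 {[4-(2-(benzyloxy)-4-ethynylphenoxy)-3-methoxyphenyl]ethynyl}triisopropylsilane
Conditions: dimethyl (1-diazo-2-oxopropyl)phosphonate, K2CO3, MeOH/THF, 0 °C to rt
Reagents that add atoms: dimethyl (1-diazo-2-oxopropyl)phosphonate, COP(=O)(OC)C(=[N+]=[N-])C(C)=O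
Why: Ohira–Bestmann homologation: methanolysis of the reagent frees the diazomethylphosphonate anion, which adds to the aldehyde, loses phosphate and N2 and rearranges to the terminal alkyne; K2CO3 in MeOH does not cleave a triisopropylsilyl alkyne.

Step 5
Reactants: 8 5-methoxyresorcinol
Product: 9 1-methoxy-3,5-bis(methoxymethoxy)benzene
Conditions: MeOCH2Cl, i-Pr2NEt, CH2Cl2, 0 °C to rt
Reagents that add atoms: chloromethyl methyl ether, COCCl
Why: Acetal protection of both phenols; the methoxymethyl ethers serve as the directing groups of the next step.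

Step 6
Reactants: 9 1-methoxy-3,5-bis(methoxymethoxy)benzene
Product: 11 2-iodo-5-methoxy-1,3-bis(methoxymethoxy)benzene, via aryllithium 10 (not isolated)
Conditions: n-BuLi, THF, 0 °C; then I2, −78 °C to rt
Reagents that add atoms: iodine, II
Why: Directed ortho-metalation; C2 lies between two chelating acetal oxygens and should be lithiated in preference to C4 and C6, which have only one acetal neighbour, and iodinolysis of 10 places iodine on the symmetry axis.

Step 7
Reactants: 11 2-iodo-5-methoxy-1,3-bis(methoxymethoxy)benzene
Product: 12 2-iodo-5-methoxybenzene-1,3-diol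
Conditions: HCl (cat.), MeOH, 40 °C
Reagents that add atoms: none
Why: Acid-catalysed transacetalisation to methanol removes both methoxymethyl groups; dilute acid and mild warming are chosen to limit ipso-protonation of the electron-rich iodide.

Step 8
Reactants: 12 2-iodo-5-methoxybenzene-1,3-diol; 13 carbon monoxide; 7 {[4-(2-(benzyloxy)-4-ethynylphenoxy)-3-methoxyphenyl]ethynyl}triisopropylsilane
Product: 16 2-(3-(benzyloxy)-4-{2-methoxy-4-[(triisopropylsilyl)ethynyl]phenoxy}phenyl)-5-hydroxy-7-methoxy-4H-chromen-4-one, via ynone 14 (not isolated), via enaminone 15 (not isolated)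
Conditions: PdCl2(PPh3)2 (5 mol %), CO (5 bar), Et2NH/DMF, 90 °C, degassed
Reagents that add atoms: none
Why: Zerovalent palladium, formed in the flask from PdCl2(PPh3)2, inserts into the C–I bond of 12, CO insertion gives a divalent aroylpalladium iodide, and this takes up the terminal alkyne of 7 (deprotonated by Et2NH, no copper) and reductively eliminates ynone 14, forming C4a–C4 and C4–C3. Et2NH then adds to the ynone to give enaminone 15, and one ortho hydroxyl attacks the amine-bearing carbon and expels Et2NH, forming O1–C2. The closest known reaction type is the palladium-catalysed carbonylative Sonogashira annulation of 2-iodophenols with terminal alkynes to flavones in a secondary amine. Ring C closes in the 6-endo mode by addition–elimination on the enaminone, which is what keeps the 5-exo closure to an aurone from competing. No stereocentre is formed. Three selectivities are needed: CO insertion before alkyne transfer (secured by CO pressure and the absence of copper, since direct coupling would end in a benzofuran), reaction at the terminal alkyne only (the triisopropylsilyl cap leaves the second alkyne without a C–H bond), and a single constitution (the two hydroxyls of 12 are related by symmetry, so either closure gives 16 and the other hydroxyl becomes the chelated 5-OH). The benzyl ether, both methyl ethers and the diaryl ether are spectators.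

Step 9
Reactants: 16 2-(3-(benzyloxy)-4-{2-methoxy-4-[(triisopropylsilyl)ethynyl]phenoxy}phenyl)-5-hydroxy-7-methoxy-4H-chromen-4-one
Product: 17 5-(benzyloxy)-2-(3-(benzyloxy)-4-{2-methoxy-4-[(triisopropylsilyl)ethynyl]phenoxy}phenyl)-7-methoxy-4H-chromen-4-one
Conditions: BnBr, K2CO3, DMF, 70 °C
Reagents that add atoms: benzyl bromide, BrCc1ccccc1
Why: Williamson benzylation of the hydrogen-bonded 5-hydroxyl, which needs warm DMF; the cap is required because a free 5-hydroxyflavone would be oxidised in step 15.

Step 10
Reactants: 17 5-(benzyloxy)-2-(3-(benzyloxy)-4-{2-methoxy-4-[(triisopropylsilyl)ethynyl]phenoxy}phenyl)-7-methoxy-4H-chromen-4-one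
Product: 18 5-(benzyloxy)-2-[3-(benzyloxy)-4-(4-ethynyl-2-methoxyphenoxy)phenyl]-7-methoxy-4H-chromen-4-one
Conditions: Bu4NF, THF (wet), 0 °C to rt
Reagents that add atoms: none
Why: Fluoride-induced protodesilylation of the alkynylsilane; benzyl ethers and the chromenone are inert.

Step 11
Reactants: 19 3,5-bis(benzyloxy)phenol
Product: 20 1,3-bis(benzyloxy)-5-(methoxymethoxy)benzene
Conditions: MeOCH2Cl, i-Pr2NEt, CH2Cl2, 0 °C to rt
Reagents that add atoms: chloromethyl methyl ether, COCCl
Why: Acetal protection of the phenol to install the one strong ortho-directing group of the ring.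

Step 12
Reactants: 20 1,3-bis(benzyloxy)-5-(methoxymethoxy)benzene
Product: 22 1,5-bis(benzyloxy)-2-iodo-3-(methoxymethoxy)benzene, via aryllithium 21 (not isolated)
Conditions: n-BuLi, THF, −20 to 0 °C; then I2, −78 °C to rt
Reagents that add atoms: iodine, II
Why: Directed ortho-metalation; the chelating acetal should direct lithium to its ortho position (two equivalent sites) and not to the carbon between the two benzyloxy groups, and the low temperature suppresses benzylic deprotonation and Wittig rearrangement.

Step 13
Reactants: 22 1,5-bis(benzyloxy)-2-iodo-3-(methoxymethoxy)benzene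
Product: 23 3,5-bis(benzyloxy)-2-iodophenol
Conditions: HCl (cat.), MeOH/THF, 40 °C
Reagents that add atoms: none
Why: Acid-catalysed transacetalisation removes the methoxymethyl group; benzyl ethers are stable to dilute acid.

Step 14
Reactants: 18 5-(benzyloxy)-2-[3-(benzyloxy)-4-(4-ethynyl-2-methoxyphenoxy)phenyl]-7-methoxy-4H-chromen-4-one; 23 3,5-bis(benzyloxy)-2-iodophenol; 13 carbon monoxide
Product: 26 5,7-bis(benzyloxy)-2-{4-[2-(benzyloxy)-4-(5-(benzyloxy)-7-methoxy-4-oxo-4H-chromen-2-yl)phenoxy]-3-methoxyphenyl}-4H-chromen-4-one, via ynone 24 (not isolated), via enaminone 25 (not isolated)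
Conditions: PdCl2(PPh3)2 (5 mol %), CO (5 bar), Et2NH/DMF, 90 °C, degassed
Reagents that add atoms: none
Why: The carbonylative Sonogashira annulation of step 8 is repeated on a 2-iodophenol with a single free hydroxyl: oxidative addition, CO insertion and alkyne coupling give ynone 24, Et2NH adds to give enaminone 25, and 6-endo addition–elimination by the only hydroxyl closes ring C of unit 2 with O5 and O7 already benzylated.

Step 15
Reactants: 26 5,7-bis(benzyloxy)-2-{4-[2-(benzyloxy)-4-(5-(benzyloxy)-7-methoxy-4-oxo-4H-chromen-2-yl)phenoxy]-3-methoxyphenyl}-4H-chromen-4-one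
Product: 28 5,7-bis(benzyloxy)-2-{4-[2-(benzyloxy)-4-(5-(benzyloxy)-3-hydroxy-7-methoxy-4-oxo-4H-chromen-2-yl)phenoxy]-3-methoxyphenyl}-3-hydroxy-4H-chromen-4-one, via bis-epoxide 27 (not isolated)
Conditions: dimethyldioxirane (acetone solution, excess), CH2Cl2, 0 °C to rt; then TsOH·H2O (cat.), CH2Cl2, rt
Reagents that add atoms: dimethyldioxirane, CC1(C)OO1
Why: Dioxirane epoxidation of the two enol-ether C2=C3 bonds of fully protected flavones, followed by acid opening of each oxirane at C2 (cation stabilised by O1 and the aryl group) and loss of H3, is the established flavone-to-flavonol conversion; the stereocentres of 27 vanish in the opening.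

Step 16
Reactants: 28 5,7-bis(benzyloxy)-2-{4-[2-(benzyloxy)-4-(5-(benzyloxy)-3-hydroxy-7-methoxy-4-oxo-4H-chromen-2-yl)phenoxy]-3-methoxyphenyl}-3-hydroxy-4H-chromen-4-one
Product: 29 3,5,7-trihydroxy-2-{4-[2-hydroxy-4-(3,5-dihydroxy-7-methoxy-4-oxo-4H-chromen-2-yl)phenoxy]-3-methoxyphenyl}-4H-chromen-4-one
Conditions: H2 (1 atm), 10% Pd/C, THF/MeOH, rt
Reagents that add atoms: none
Why: Hydrogenolysis of four benzyl aryl ethers under neutral conditions; the methyl ethers and the diaryl ether are inert and the conjugated pyranones should not be reduced at atmospheric pressure.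

## Compound list

1 | 4-fluoro-3-hydroxybenzaldehyde | O=Cc1ccc(F)c(O)c1 | starting material
2 | 3-(benzyloxy)-4-fluorobenzaldehyde | O=Cc1ccc(F)c(OCc2ccccc2)c1 | intermediate
3 | 4-iodo-2-methoxyphenol | COc1cc(I)ccc1O | starting material
4 | 3-(benzyloxy)-4-(4-iodo-2-methoxyphenoxy)benzaldehyde | O=Cc1ccc(Oc2ccc(I)cc2OC)c(OCc2ccccc2)c1 | intermediate
5 | (triisopropylsilyl)acetylene | C#C[Si](C(C)C)(C(C)C)C(C)C | starting material
6 | 3-(benzyloxy)-4-{2-methoxy-4-[(triisopropylsilyl)ethynyl]phenoxy}benzaldehyde | O=Cc1ccc(Oc2ccc(C#C[Si](C(C)C)(C(C)C)C(C)C)cc2OC)c(OCc2ccccc2)c1 | intermediate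
7 | {[4-(2-(benzyloxy)-4-ethynylphenoxy)-3-methoxyphenyl]ethynyl}triisopropylsilane | C#Cc1ccc(Oc2ccc(C#C[Si](C(C)C)(C(C)C)C(C)C)cc2OC)c(OCc2ccccc2)c1 | intermediate
8 | 5-methoxyresorcinol | COc1cc(O)cc(O)c1 | starting material
9 | 1-methoxy-3,5-bis(methoxymethoxy)benzene | COCOc1cc(OC)cc(OCOC)c1 | intermediate
10 | [4-methoxy-2,6-bis(methoxymethoxy)phenyl]lithium | [Li]c1c(OCOC)cc(OC)cc1OCOC | intermediate (not isolated)
11 | 2-iodo-5-methoxy-1,3-bis(methoxymethoxy)benzene | COCOc1cc(OC)cc(OCOC)c1I | intermediate
12 | 2-iodo-5-methoxybenzene-1,3-diol | COc1cc(O)c(I)c(O)c1 | intermediate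
13 | carbon monoxide | [C-]#[O+] | starting material
14 | 1-(2,6-dihydroxy-4-methoxyphenyl)-3-(3-(benzyloxy)-4-{2-methoxy-4-[(triisopropylsilyl)ethynyl]phenoxy}phenyl)prop-2-yn-1-one | COc1cc(O)c(C(=O)C#Cc2ccc(Oc3ccc(C#C[Si](C(C)C)(C(C)C)C(C)C)cc3OC)c(OCc3ccccc3)c2)c(O)c1 | intermediate (not isolated)
15 | 3-(diethylamino)-1-(2,6-dihydroxy-4-methoxyphenyl)-3-(3-(benzyloxy)-4-{2-methoxy-4-[(triisopropylsilyl)ethynyl]phenoxy}phenyl)prop-2-en-1-one | COc1cc(O)c(C(=O)C=C(N(CC)CC)c2ccc(Oc3ccc(C#C[Si](C(C)C)(C(C)C)C(C)C)cc3OC)c(OCc3ccccc3)c2)c(O)c1 | intermediate (not isolated)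
16 | 2-(3-(benzyloxy)-4-{2-methoxy-4-[(triisopropylsilyl)ethynyl]phenoxy}phenyl)-5-hydroxy-7-methoxy-4H-chromen-4-one | COc1cc(O)c2c(=O)cc(-c3ccc(Oc4ccc(C#C[Si](C(C)C)(C(C)C)C(C)C)cc4OC)c(OCc5ccccc5)c3)oc2c1 | intermediate
17 | 5-(benzyloxy)-2-(3-(benzyloxy)-4-{2-methoxy-4-[(triisopropylsilyl)ethynyl]phenoxy}phenyl)-7-methoxy-4H-chromen-4-one | COc1cc(OCc2ccccc2)c2c(=O)cc(-c3ccc(Oc4ccc(C#C[Si](C(C)C)(C(C)C)C(C)C)cc4OC)c(OCc5ccccc5)c3)oc2c1 | intermediate
18 | 5-(benzyloxy)-2-[3-(benzyloxy)-4-(4-ethynyl-2-methoxyphenoxy)phenyl]-7-methoxy-4H-chromen-4-one | COc1cc(OCc2ccccc2)c2c(=O)cc(-c3ccc(Oc4ccc(C#C)cc4OC)c(OCc5ccccc5)c3)oc2c1 | intermediate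
19 | 3,5-bis(benzyloxy)phenol | Oc1cc(OCc2ccccc2)cc(OCc2ccccc2)c1 | starting material
20 | 1,3-bis(benzyloxy)-5-(methoxymethoxy)benzene | COCOc1cc(OCc2ccccc2)cc(OCc2ccccc2)c1 | intermediate
21 | [2,4-bis(benzyloxy)-6-(methoxymethoxy)phenyl]lithium | [Li]c1c(OCOC)cc(OCc2ccccc2)cc1OCc1ccccc1 | intermediate (not isolated)
22 | 1,5-bis(benzyloxy)-2-iodo-3-(methoxymethoxy)benzene | COCOc1cc(OCc2ccccc2)cc(OCc2ccccc2)c1I | intermediate
23 | 3,5-bis(benzyloxy)-2-iodophenol | Oc1cc(OCc2ccccc2)cc(OCc2ccccc2)c1I | intermediate
24 | 1-[2,4-bis(benzyloxy)-6-hydroxyphenyl]-3-{4-[2-(benzyloxy)-4-(5-(benzyloxy)-7-methoxy-4-oxo-4H-chromen-2-yl)phenoxy]-3-methoxyphenyl}prop-2-yn-1-one | COc1cc(OCc2ccccc2)c2c(=O)cc(-c3ccc(Oc4ccc(C#CC(=O)c5c(O)cc(OCc6ccccc6)cc5OCc5ccccc5)cc4OC)c(OCc5ccccc5)c3)oc2c1 | intermediate (not isolated)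
25 | 1-[2,4-bis(benzyloxy)-6-hydroxyphenyl]-3-(diethylamino)-3-{4-[2-(benzyloxy)-4-(5-(benzyloxy)-7-methoxy-4-oxo-4H-chromen-2-yl)phenoxy]-3-methoxyphenyl}prop-2-en-1-one | COc1cc(OCc2ccccc2)c2c(=O)cc(-c3ccc(Oc4ccc(C(N(CC)CC)=CC(=O)c5c(O)cc(OCc6ccccc6)cc5OCc5ccccc5)cc4OC)c(OCc5ccccc5)c3)oc2c1 | intermediate (not isolated)
26 | 5,7-bis(benzyloxy)-2-{4-[2-(benzyloxy)-4-(5-(benzyloxy)-7-methoxy-4-oxo-4H-chromen-2-yl)phenoxy]-3-methoxyphenyl}-4H-chromen-4-one | COc1cc(OCc2ccccc2)c2c(=O)cc(-c3ccc(Oc4ccc(-c5cc(=O)c6c(OCc7ccccc7)cc(OCc7ccccc7)cc6o5)cc4OC)c(OCc5ccccc5)c3)oc2c1 | intermediate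
27 | bis(2,3-epoxide) of 26 (both C2–C3 bonds bridged by oxygen; mixture of stereoisomers) | COc1cc(OCc2ccccc2)c2c(c1)OC1(c3ccc(Oc4ccc(C56OC5C(=O)c5c(OCc7ccccc7)cc(OCc7ccccc7)cc5O6)cc4OC)c(OCc5ccccc5)c3)OC1C2=O | intermediate (not isolated)
28 | 5,7-bis(benzyloxy)-2-{4-[2-(benzyloxy)-4-(5-(benzyloxy)-3-hydroxy-7-methoxy-4-oxo-4H-chromen-2-yl)phenoxy]-3-methoxyphenyl}-3-hydroxy-4H-chromen-4-one | COc1cc(OCc2ccccc2)c2c(=O)c(O)c(-c3ccc(Oc4ccc(-c5oc6cc(OCc7ccccc7)cc(OCc7ccccc7)c6c(=O)c5O)cc4OC)c(OCc5ccccc5)c3)oc2c1 | intermediate
29 | 3,5,7-trihydroxy-2-{4-[2-hydroxy-4-(3,5-dihydroxy-7-methoxy-4-oxo-4H-chromen-2-yl)phenoxy]-3-methoxyphenyl}-4H-chromen-4-one | COc1cc(O)c2c(=O)c(O)c(-c3ccc(Oc4ccc(-c5oc6cc(O)cc(O)c6c(=O)c5O)cc4OC)c(O)c3)oc2c1 | target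

## Step count and least certain steps

Total: 16 steps. Longest linear sequence: 10 steps (1, 2, 3, 4, 8, 9, 10, 14, 15, 16). Steps 5–7 and 11–13 are three-step side branches.

**Step 8 (key step).** Oxidative addition into a C–I bond flanked by two hydroxyls on a very electron-rich ring may be slow, so reductive loss of iodine can overtake it. The aroylpalladium may be captured by Et2NH to give an amide. Alkyne transfer may precede CO insertion and lead to a benzofuran. Ring closure may leak into the 5-exo mode. The fallback sets out from aldehyde 6 and returns at 16, and it makes ring C by diketone cyclodehydration instead of carbonylation: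
- Pinnick oxidation (NaClO2, NaH2PO4, 2-methyl-2-butene) would give 3-(benzyloxy)-4-{2-methoxy-4-[(triisopropylsilyl)ethynyl]phenoxy}benzoic acid F1.
- Oxalyl chloride would convert it into 3-(benzyloxy)-4-{2-methoxy-4-[(triisopropylsilyl)ethynyl]phenoxy}benzoyl chloride F2.
- Purchasable 1-(2,6-dihydroxy-4-methoxyphenyl)ethanone F3, deprotonated three times with LiN(SiMe3)2 in THF at −78 °C, would be acylated on carbon by F2 to give 1-(2,6-dihydroxy-4-methoxyphenyl)-3-(3-(benzyloxy)-4-{2-methoxy-4-[(triisopropylsilyl)ethynyl]phenoxy}phenyl)propane-1,3-dione F4.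
- Warm acetic acid with a trace of H2SO4 would close F4 to 16. The two hydroxyls are again equivalent.

**Step 14.** The same processes threaten as in step 8, now with the valuable alkyne 18 as the limiting partner and with a less soluble product. The fallback sets out from 23 and 18 and returns at 26, and it brings the carbonyl carbon in as an acid chloride, so that no palladium has to insert into the hindered C–I bond:
- Iodine–lithium exchange on 23 (n-BuLi, 2 equiv, THF, −78 °C) and quenching with CO2 would give 2,4-bis(benzyloxy)-6-hydroxybenzoic acid F5.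
- Acetic anhydride in pyridine would give 2-(acetyloxy)-4,6-bis(benzyloxy)benzoic acid F6.
- Oxalyl chloride would give 2-(acetyloxy)-4,6-bis(benzyloxy)benzoyl chloride F7.
- Acyl Sonogashira coupling of F7 with 18 (PdCl2(PPh3)2, CuI, Et3N, THF, rt) would give 3,5-bis(benzyloxy)-2-(3-{4-[2-(benzyloxy)-4-(5-(benzyloxy)-7-methoxy-4-oxo-4H-chromen-2-yl)phenoxy]-3-methoxyphenyl}prop-2-ynoyl)phenyl acetate F8.
- Et2NH would then remove the acetyl group, add to the ynone and close ring C in the 6-endo mode to give 26.

**Step 7.** Ipso-protonation of the iodide, which is para to a methoxy group and ortho to two oxygens, may cause loss of iodine during the acid deprotection. Incomplete regiocontrol in the lithiation of step 6 would also surface here as an inseparable isomer. The fallback sets out from 8 and returns at 12. It is a direct electrophilic iodination with I2 and NaHCO3 in water at 0 °C, conditions under which resorcinols are iodinated between the two hydroxyls. No acid is involved and no new compound is made (F0).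

**Step 15.** Epoxidation of the second pyranone may stall after the first. Excess dioxirane may oxidise benzylic C–H bonds. The oxiranes may open along other paths than the desired elimination. The fallback sets out from 26 and returns at 28, and it makes C3 a nucleophile instead of epoxidising it. Double lithiation at C3 with LiN(i-Pr)2 in THF at −78 °C and trapping with B(OMe)3 would give the bis(dimethyl boronate) of 26 at both C3 positions F9. Oxidation with H2O2 in acetic acid would then give 28.

## Further compounds

F1 | step 8 | 3-(benzyloxy)-4-{2-methoxy-4-[(triisopropylsilyl)ethynyl]phenoxy}benzoic acid | OC(=O)c1ccc(Oc2ccc(C#C[Si](C(C)C)(C(C)C)C(C)C)cc2OC)c(OCc2ccccc2)c1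
F2 | step 8 | 3-(benzyloxy)-4-{2-methoxy-4-[(triisopropylsilyl)ethynyl]phenoxy}benzoyl chloride | ClC(=O)c1ccc(Oc2ccc(C#C[Si](C(C)C)(C(C)C)C(C)C)cc2OC)c(OCc2ccccc2)c1
F3 | step 8 | 1-(2,6-dihydroxy-4-methoxyphenyl)ethanone | CC(=O)c1c(O)cc(OC)cc1O
F4 | step 8 | 1-(2,6-dihydroxy-4-methoxyphenyl)-3-(3-(benzyloxy)-4-{2-methoxy-4-[(triisopropylsilyl)ethynyl]phenoxy}phenyl)propane-1,3-dione | COc1cc(O)c(C(=O)CC(=O)c2ccc(Oc3ccc(C#C[Si](C(C)C)(C(C)C)C(C)C)cc3OC)c(OCc3ccccc3)c2)c(O)c1
F5 | step 14 | 2,4-bis(benzyloxy)-6-hydroxybenzoic acid | OC(=O)c1c(O)cc(OCc2ccccc2)cc1OCc1ccccc1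
F6 | step 14 | 2-(acetyloxy)-4,6-bis(benzyloxy)benzoic acid | CC(=O)Oc1cc(OCc2ccccc2)cc(OCc2ccccc2)c1C(=O)O
F7 | step 14 | 2-(acetyloxy)-4,6-bis(benzyloxy)benzoyl chloride | CC(=O)Oc1cc(OCc2ccccc2)cc(OCc2ccccc2)c1C(=O)Cl
F8 | step 14 | 3,5-bis(benzyloxy)-2-(3-{4-[2-(benzyloxy)-4-(5-(benzyloxy)-7-methoxy-4-oxo-4H-chromen-2-yl)phenoxy]-3-methoxyphenyl}prop-2-ynoyl)phenyl acetate | COc1cc(OCc2ccccc2)c2c(=O)cc(-c3ccc(Oc4ccc(C#CC(=O)c5c(OC(C)=O)cc(OCc6ccccc6)cc5OCc5ccccc5)cc4OC)c(OCc5ccccc5)c3)oc2c1
F0 | step 7 | none | none
F9 | step 15 | bis(dimethyl boronate) of 26 at both C3 positions | COc1cc(OCc2ccccc2)c2c(=O)c(B(OC)OC)c(-c3ccc(Oc4ccc(-c5oc6cc(OCc7ccccc7)cc(OCc7ccccc7)c6c(=O)c5B(OC)OC)cc4OC)c(OCc5ccccc5)c3)oc2c1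
A1 | alternative 1 | methyl 3-(benzyloxy)-4-[4-(1,3-dioxolan-2-yl)-2-methoxyphenoxy]benzoate | COC(=O)c1ccc(Oc2ccc(C3OCCO3)cc2OC)c(OCc2ccccc2)c1
A2 | alternative 1 | methyl 3-(benzyloxy)-2-oxo-2H-pyran-5-carboxylate | COC(=O)C1=COC(=O)C(OCc2ccccc2)=C1
A3 | alternative 1 | 2-[4-(ethynyloxy)-3-methoxyphenyl]-1,3-dioxolane | C#COc1ccc(C2OCCO2)cc1OC
A4 | alternative 2 | 2-{3-(benzyloxy)-4-[4-(5,7-difluoro-4-oxochromen-2-yl)-2-methoxyphenoxy]phenyl}-5-fluoro-7-methoxychromen-4-one | COc1cc(F)c2c(=O)cc(-c3ccc(Oc4ccc(-c5cc(=O)c6c(F)cc(F)cc6o5)cc4OC)c(OCc7ccccc7)c3)oc2c1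
A5 | alternative 2 | 1-(2,6-difluoro-4-methoxyphenyl)-3-(3-(benzyloxy)-4-{2-methoxy-4-[3-oxo-3-(2,4,6-trifluorophenyl)propanoyl]phenoxy}phenyl)propane-1,3-dione | COc1cc(F)c(C(=O)CC(=O)c2ccc(Oc3ccc(C(=O)CC(=O)c4c(F)cc(F)cc4F)cc3OC)c(OCc3ccccc3)c2)c(F)c1
A6 | alternative 3 | 3,5,7-tris(benzyloxy)-2-{4-[2-(benzyloxy)-4-bromophenoxy]-3-methoxyphenyl}chromen-4-one | O=c1c(OCc2ccccc2)c(-c2ccc(Oc3ccc(Br)cc3OCc3ccccc3)c(OC)c2)oc2cc(OCc3ccccc3)cc(OCc3ccccc3)c12
A7 | alternative 3 | 2-(benzyloxy)-1-{4-[2-(benzyloxy)-4-bromophenoxy]-3-methoxyphenyl}ethan-1-one | O=C(COCc1ccccc1)c1ccc(Oc2ccc(Br)cc2OCc2ccccc2)c(OC)c1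
A8 | alternative 3 | 5,7-bis(benzyloxy)-2,2-dimethyl-4H-1,3-benzodioxin-4-one | CC1(C)OC(=O)c2c(OCc3ccccc3)cc(OCc3ccccc3)cc2O1
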